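| setting | Tuesday's | Monday's | flask |
|---|---|---|---|
| substrate | 0.050 M | 0.050 M | 0.050 M |
| gas | 2.3 mM (held) | 2.3 mM (held) | 2.3 mM (held) |
| capture agent | 3.4 mM | 7.5 mM | 5.00 mM |
| remark | run made earlier | run made earlier |  |
| time |  |  | 6.0 d |

| run | time / d | isomer of the product / % | target / % |
|---|---|---|---|
| Tuesday's | 1.25 | 78 | 0 |
| Tuesday's | 2.50 | 67 | 0 |
| Tuesday's | 4.00 | 56 | 0 |
| Tuesday's | 5.00 | 49 | 0 |
| Tuesday's | 6.00 | 40 | 1 |
| Tuesday's | 8.00 | 31 | 3 |
| Monday's | 0.625 | 79 | 0 |
| Monday's | 1.04 | 72 | 0 |
| Monday's | 1.67 | 70 | 0 |
| Monday's | 2.50 | 60 | 0 |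
| Monday's | 4.00 | 49 | 0 |
| Monday's | 8.00 | 27 | 1 |

(each reading ± 1.5 percentage points)

- at the start none of the gas is in solution

* share of isomer of the product in isomer of the product plus target at 6.0 min
* share of isomer of the product in isomer of the product plus target at 6.0 d
* which of isomer of the product and target there is more of at 6.0 d

By amounts, the flask holds 5.00 mM of capture agent against 0.050 M of substrate, so capture agent is the limiting reagent of the capture step. As a fraction of the substrate charge it is 10.0 %, here called the capture share.

1. The reckoning assumes that one capture agent withdraws one substrate's worth. The isomer in the flask then starts from 90.0 % of the charge.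

2. Tuesday's isomer falls from 78 % to 31 % between 1.25 d and 8.00 d, a first-order constant of 0.137 d⁻¹. Run back to zero time, this gives 92.6 %, and Tuesday's capture share predicts 93.2 %. Readings and charge are different sources, so this checks the balance.

3. The flask at 6.0 d then holds 39.6 % isomer.

4. The weak link is a constant from one run. Monday's readings give 0.146 d⁻¹, the mean is 0.141 d⁻¹, and the flask's isomer becomes 38.6 %.

5. Tuesday's target reads 1 % at 6.00 d, with a scatter of 1.5 percentage points. At face value, the flask's share is 97.5 %, with isomer ahead. The earliest reading comes later than 6.0 min, so this reckoning gives no share there.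

The forecast commits to 100 % at 6.0 min, 98.7 % at 6.0 d, and isomer of the product ahead; its share at 6.0 d is higher than the 97.5 % reckoned here. Its ground: “the agent apparently intercepts target or its precursor until it is used up”.

The flask gives 80.3 % at 6.0 min and 99.8 % at 6.0 d, with isomer of the product ahead, 41.0 % against 0.0789 %.

    gas ⇌ reagent, rate k1*(csat - [reagent]) (kL = 0.590 min⁻¹)
    open intermediate ⇌ isomer of the product (K = 310, k = 0.650 min⁻¹)
    open intermediate + capture agent → trapped intermediate (k = 13.0 L mol⁻¹ min⁻¹)
    substrate + reagent → open intermediate + by-product (k = 21.0 L mol⁻¹ min⁻¹)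
    reagent + target → over-reaction product (k = 20.0 L mol⁻¹ min⁻¹)
    open intermediate ⇌ target (K = 0.640, k = 1.10 min⁻¹)

In the flask, isomer returns to open intermediate with a half-life of 0.23 d, short against 6.0 d. Trapped intermediate stands at 10.0 % at 6.00 d, level with the capture share, and capture agent stands at 0 % of its own charge.

The neighbour flask with 0.020 M of capture agent has a capture share of 40.0 %, which gives 25.7 % isomer at 6.0 d. Computed, it holds 26.8 % isomer and 40.0 % trapped intermediate.

The numbers in the tables are calculated on assumed constants, and the scatter is random.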